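## Structural features

The target 16 is a dimethyl succinate whose C-2 and C-3 each carry a 1,4-benzoquinone ring bonded through quinone carbon C-2, and each quinone bears an (E)-geranyl chain on C-6. In each ring the C-1 carbonyl therefore lies between the two carbon-substituted positions C-2 and C-6, whereas the C-4 carbonyl lies between the two CH carbons C-3 and C-5. The two halves are constitutionally identical and meet at the succinate C-2–C-3 bond, whose adjacent stereocentres carry the same four substituents with opposite descriptors (2R,3S), so 16 is the achiral meso diastereomer and only relative configuration has to be secured. Fragile elements are the quinones (base, nucleophiles, reductants), the two methine hydrogens activated by both an ester and a quinone (epimerisation, quinone-methide tautomerism), the four trisubstituted alkenes (acid, electrophilic oxidants), the ring–CH2–CH=C units and the methyl esters. The real difficulty is the 1,2,3,5-substitution pattern of each ring, in which both carbon substituents flank the same oxygen and neither can direct a classical aromatic substitution, together with the meso relation of two vicinal aryl-bearing methines. The key step uses exactly this pattern: oxygen-bearing C-1 between C-2 and C-6 and oxygen-bearing C-4 between two CH carbons is what an alkenyl(methoxy)carbene, one CO ligand and a terminal alkyne assemble. The twofold symmetry lets both rings be made in one operation on a bridged bis(carbene).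

## Logic of the disconnections

**16 to 15.** No skeletal bond is cut; the four quinone C=O groups are traced back to four aryl O–CH3 bonds. Quinones would survive neither the base needed to set the configuration nor the reduction that installs the carboxy carbons, whereas 1,4-dimethoxyarenes survive both. All earlier chemistry then runs on robust arenes. The forward oxidation must attack two electron-rich rings faster than four trisubstituted alkenes, and must be acidic, cold and brief so that C-2 and C-3 keep their configuration.

**15 to 14.** Only the C-2–H and C-3–H bonds are involved; the meso relation is derived by equilibration of a diastereomer mixture. There is no reagent-controlled way to create two identical benzylic ester centres in a meso relation, but both are enolisable. The preceding C–C bond formation therefore need not be diastereoselective. The forward step demands that the meso diester be the thermodynamically preferred, or the less soluble, isomer.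

**14 to 12.** The two C(α)–CO2 bonds and the two ester O–CH3 bonds are cut, so the carboxy carbons come from CO2. The central C=C of 12 is the only place where two electrons turn both benzylic carbons into nucleophiles at once. A C42 diester with two stereocentres becomes a symmetric C38 compound with none. The forward step demands that the electron-rich diarylethene accept electrons in competition with CO2 and that no proton source is present.

**12 to 11.** The two O–CH3 bonds at the hindered ring oxygens are cut. Free hydroxyl groups would protonate the carbanions of the carboxylation, and the methyl ether is also the mask for the later quinone oxygen. This links the route to the direct product of the ring-forming step. The forward step has to alkylate a 2,6-disubstituted phenoxide.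

**11 to 6 and two molecules of 9.** With phenol numbering (C-1 OH, C-2 bridge, C-4 OMe, C-6 geranyl), three bonds are cut in each ring: C-4–C-5, C-6–C-1 and C-1–C-2. C-1 is traced to a CO ligand, C-5 and C-6 to the alkyne, and C-4, C-3 and C-2 to the alkenylcarbene unit. The cut is made here because no substituent of the ring can direct a classical construction, whereas this mode fixes the pattern by connectivity. Both rings, all ring substituents and the bridging E-alkene come from one acyclic, symmetric precursor. The forward step needs regioselective alkyne insertion at both termini, independent reaction of the two chromium centres and survival of the central alkene.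

**6 to two molecules of 3 and 5.** The C-2=C-3 and C-6=C-7 double bonds of the octatriene bridge are cut (carbene carbons C-1 and C-8). The methyl group of 3 is acidic enough for an aldol-type condensation, which delivers E-alkenes. The C8 bridge becomes C2 + C4 + C2 with the central E-alkene already present in 5. Both aldehyde groups must condense before the dialdehyde oligomerises.

**5 to 4, and 3 to 1.** For 5 the two C=O groups are returned to acetal C–O bonds, because 4 is a stable commercial form of an unstable dialdehyde. For 3 the C(carbene)–CH3 and O–CH3 bonds are cut, which leads back to 1, an organolithium and a methylating agent. The hydrolysis must leave no acid behind, and the O-alkylation needs a hard electrophile.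

**9 to 7 and 8.** The bond between the propargylic CH2 (C-3) and the alkyne carbon C-2 is cut. An allylic bromide and an ethynyl nucleophile are both commercial, so C12 becomes C10 + C2. The coupling must occur at the primary allylic carbon without allylic transposition or loss of E geometry.

## Other disconnections considered

Alternative 1: The cut falls on the two bonds between the succinate α-carbons and the rings. In the forward direction the bis(silyl ketene acetal) 1,4-dimethoxy-1,4-bis(trimethylsilyloxy)buta-1,3-diene A3 would add twice, under catalytic Me3SiOSO2CF3, to the unsubstituted β-carbon next to the acetal carbon of the quinone monoacetal 3-geranyl-4,4-dimethoxycyclohexa-2,5-dien-1-one A2, and NaOMe in MeOH would then induce loss of methanol and aromatisation to dimethyl meso-2,3-bis(3-geranyl-5-hydroxy-2-methoxyphenyl)succinate A1. In its favour, the plan is convergent, forms the congested C(α)–aryl bonds directly and needs neither stoichiometric chromium nor electrolysis. The methoxide treatment could equilibrate the stereocentres in the same operation, and A1 is a 4-methoxyphenol that could be oxidised to the quinone without a methylation and demethylation detour, so on endgame length this alternative is better than the chosen plan. Against it, A2 would have to come from 3-geranyl-4-methoxyphenol A4 by oxidation in methanol, and A4 carries its geranyl group ortho to the methoxy and not to the hydroxyl group, which is the isomer that direct C-geranylation of a hydroquinone monoether does not favour. The silyl triflate can also ionise the acetal of A2 to a cation held next to the geranyl alkene, inviting cation–olefin cyclisation or attack α to the carbonyl. In addition A3 is an electron-rich diene that may cycloadd to the enone, and the second addition must occur at a centre already carrying an aryl group. In comparison, on structure this plan buys the rings and must set the 1,2,3,5-pattern by aromatic chemistry, whereas the chosen plan builds it by connectivity. On mechanism it is Lewis-acid cation chemistry next to acid-sensitive chains, against neutral thermal organometallic chemistry. On step economy the two are about equal once the making of A2 is counted.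

Alternative 2: The cut falls on the two ring–CH2 bonds of the geranyl chains. In the forward direction the dibromide dimethyl meso-2,3-bis(3-bromo-2,5-dimethoxyphenyl)succinate A6 and two equivalents of geranyltributylstannane A7 would couple under Pd(PPh3)4 (zerovalent palladium) in DMF to give dimethyl meso-2,3-bis(3-geranyl-2,5-dimethoxyphenyl)succinate A5, and because A5 is the same compound as 15 the same final oxidation would follow. In its favour, the fragile chains arrive last. The stereocentres can be settled on the chain-free and probably crystalline core A6, where meso and racemic forms should be easier to separate than on the oily substrate of the chosen plan, and on this point the alternative is better. The coupling is neutral and catalytic in palladium, and the arene pattern of A6 is reachable by bromination ortho to a phenolic hydroxyl, which is the equal of the chosen plan in availability. Against it, allyl transfer from A7 can pass through η3-allyl palladium species, which may give branched product or erode the E geometry. The aryl bromide is electron-rich and flanked by a methoxy group, so oxidative addition should be slow, two couplings must both succeed, and the tin waste from A7 is stoichiometric. Further, A6 still needs a separate bond formation between two benzylic carbons, and the cathodic CO2 route is closed to aryl bromides. In comparison, on structure this plan leaves the succinate core unsolved. On mechanism the chosen plan never makes an allyl–metal species, so the E-alkene next to the ring is safer there. On step economy the two are comparable and converge on the same penultimate compound.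

Alternative 3: The cut falls on the two C(α)–CO2H bonds. In the forward direction the stilbene (E)-1,2-bis(3-geranyl-2,5-dimethoxyphenyl)ethene A9, which is the same compound as 12, would be electrolysed at constant current at a carbon cathode in DMF with Bu4NBF4 under CO2 with a sacrificial Mg anode, and acidification of the magnesium salt would give meso-2,3-bis(3-geranyl-2,5-dimethoxyphenyl)succinic acid A8. In its favour, both carboxy carbons come from CO2 and both stereocentres form in one operation on a symmetric substrate. The chosen plan uses the same transformation in step 7, so on this step the two are equal. If A9 were made from arene building blocks, for example by reductive coupling of 3-geranyl-2,5-dimethoxybenzaldehyde A10 with low-valent titanium from TiCl4 and Zn, no chromium carbonyl chemistry would be needed, which is better for scale and waste. Against it, nothing in the electrolysis biases the two centres towards meso, so A8 would be expected together with its racemic diastereomer. A dicarboxylate also resists enolisation, so A8 would still have to be esterified and equilibrated, as in steps 7 and 8. Finally A10 requires geranylation of a metalated arene, with its own SN2 versus SN2' question, and is not reached by simple directed metalation. In comparison, on structure this cut solves only the side chain and leaves the ring pattern to aromatic chemistry, whereas the chosen plan adds a ring-forming solution for the same stilbene. The mechanism of the shared step is identical, and step economy to the stilbene is about equal.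

Key step: step 5

Remark on the chemistry: "geranyl" denotes (2E)-3,7-dimethylocta-2,6-dien-1-yl throughout, and the target stereocentres are read as (2R,3S), which with identical substituents is the meso form.

## Route

Step 1
Reactants: 1 chromium hexacarbonyl
Product: 3 pentacarbonyl(1-methoxyethylidene)chromium, via lithium acetylpentacarbonylchromate 2 (not isolated)
Conditions: MeLi, Et2O, 0 °C to rt; then Me3OBF4, H2O/CH2Cl2, 0 °C
Reagents that add atoms: methyllithium, [Li]C; trimethyloxonium tetrafluoroborate, C[O+](C)C.F[B-](F)(F)F
Why: Fischer carbene synthesis: the organolithium adds to a carbonyl ligand to give the acyl chromate, whose hard oxygen is methylated by the Meerwein salt.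

Step 2
Reactants: 4 fumaraldehyde bis(dimethyl acetal)
Product: 5 fumaraldehyde
Conditions: Amberlyst-15 (sulfonic acid resin), acetone/H2O (excess water), rt; filter, concentrate cold, use at once
Reagents that add atoms: water, O
Why: Acid-catalysed acetal hydrolysis; the solid acid is filtered off so the sensitive dialdehyde is obtained acid-free with its E-alkene untouched.

Step 3
Reactants: 3 pentacarbonyl(1-methoxyethylidene)chromium (2.2 equiv); 5 fumaraldehyde
Product: 6 μ-[(2E,4E,6E)-1,8-dimethoxyocta-2,4,6-triene-1,8-diylidene]bis(pentacarbonylchromium)
Conditions: Et3N, Me3SiCl, Et2O, rt, Ar, dark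
Reagents that add atoms: none
Why: Aldol-type condensation of a methyl(alkoxy)carbene complex with an aldehyde: Et3N deprotonates the acidic methyl group, the anion adds to each aldehyde, and Me3SiCl silylates the aldolate and drives elimination to the conjugated E-alkene; both ends of 5 should react in the same way.

Step 4
Reactants: 7 geranyl bromide; 8 ethynylmagnesium bromide (2.5 equiv)
Product: 9 (E)-5,9-dimethyldeca-4,8-dien-1-yne
Conditions: CuCl (5 mol %), THF, 0 to 50 °C
Reagents that add atoms: none
Why: Copper-catalysed coupling of an alkynyl Grignard reagent with a primary allylic bromide, which should occur at the primary carbon with the E-alkene retained; excess 8 suppresses a second alkylation of the product acetylide.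

Step 5
Reactants: 6 μ-[(2E,4E,6E)-1,8-dimethoxyocta-2,4,6-triene-1,8-diylidene]bis(pentacarbonylchromium); 9 (E)-5,9-dimethyldeca-4,8-dien-1-yne (3 equiv)
Product: 11 2,2'-[(E)-ethene-1,2-diyl]bis(6-geranyl-4-methoxyphenol), via bis(tricarbonylchromium) arene complex 10 (not isolated)
Conditions: THF (0.03 M, degassed), 50 °C, Ar; then air, rt, filtration through silica
Reagents that add atoms: none
Why: Loss of one cis-CO from each Cr(CO)5 terminus lets alkyne 9 coordinate and insert into the Cr=C bond with its CH carbon bonding to the carbene carbon, because the carbon carrying the geranyl CH2 avoids the methoxy-bearing centre and stays on chromium. A CO ligand then migrates onto that carbon to give a chromium-bound dienylketene, whose ketene carbon bonds to the β-carbon of the original alkenyl unit; tautomerisation of the cyclohexadienone gives the phenol as its η6-Cr(CO)3 complex 10, and air then oxidises the metal off to free 11. The closest known reaction type is the Dötz benzannulation of β-substituted alkenyl(methoxy)carbene chromium complexes with terminal alkynes, which has also been run twice in one molecule on bis(carbene) complexes. Each of the two rings closes by a thermal 6π electrocyclisation of the dienylketene followed by enolisation. No stereocentre is formed; the central C-4=C-5 alkene of 6 belongs to neither reacting unit and should be carried through with its E geometry to become the stilbene double bond. The selectivities needed are regiochemistry of insertion (secured by the terminal alkyne), benzannulation instead of cyclopentannulation (secured by chromium, the methoxy donor and THF at moderate temperature) and six- instead of eight-membered closure (secured by the E geometry at C-2=C-3 and C-6=C-7 of 6, which holds the remaining diene away from the ketene carbon). The trisubstituted alkenes of 9 are neither electron-poor nor strongly donating and are one CH2 away from the alkyne, so they should be neither cyclopropanated nor inserted, and the E geometry of the bridge keeps the first-formed phenol oxygen away from the still unreacted carbene terminus.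

Step 6
Reactants: 11 2,2'-[(E)-ethene-1,2-diyl]bis(6-geranyl-4-methoxyphenol)
Product: 12 (E)-1,2-bis(3-geranyl-2,5-dimethoxyphenyl)ethene
Conditions: MeI (excess), K2CO3, acetone, reflux
Reagents that add atoms: iodomethane, CI
Why: Williamson ether synthesis; the 2,6-disubstituted phenoxide is hindered but methyl iodide is small, and the CH2 between ring and alkene is not acidic enough for carbonate.

Step 7
Reactants: 12 (E)-1,2-bis(3-geranyl-2,5-dimethoxyphenyl)ethene
Product: 14 dimethyl 2,3-bis(3-geranyl-2,5-dimethoxyphenyl)succinate (meso/racemic mixture), via magnesium dicarboxylate 13 (not isolated)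
Conditions: CO2 (1 atm), Bu4NBF4, DMF, glassy-carbon cathode, Mg anode, undivided cell, constant current, −10 °C; then MeI, K2CO3, 50 °C
Reagents that add atoms: carbon dioxide, O=C=O; iodomethane, CI
Why: Electroreductive dicarboxylation of a stilbene: the cathodically formed radical anion adds to CO2, the resulting benzylic radical is reduced and carboxylated again, and Mg2+ from the anode pairs with the dicarboxylate, which is then O-methylated in the same pot. The two stereocentres form without control, so a mixture is expected; isolated alkenes and aryl ethers are not reduced at this potential.

Step 8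
Reactants: 14 dimethyl 2,3-bis(3-geranyl-2,5-dimethoxyphenyl)succinate (meso/racemic mixture)
Product: 15 dimethyl (2R,3S)-2,3-bis(3-geranyl-2,5-dimethoxyphenyl)succinate (meso)
Conditions: NaOMe (0.5 equiv), MeOH/THF, rt to 50 °C
Reagents that add atoms: none
Why: Base-mediated epimerisation through the ester enolates; the meso diester, with aryl and ester groups anti, is expected to be the favoured and less soluble isomer, which fixes the (2R,3S) relation, and methoxide in methanol makes transesterification degenerate.

Step 9
Reactants: 15 dimethyl (2R,3S)-2,3-bis(3-geranyl-2,5-dimethoxyphenyl)succinate (meso)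
Product: 16 dimethyl (2R,3S)-2,3-bis(5-geranyl-3,6-dioxocyclohexa-1,4-dien-1-yl)succinate (meso), the target
Conditions: (NH4)2Ce(NO3)6 (5 equiv), MeCN/H2O, 0 °C, short contact
Reagents that add atoms: water, O
Why: Oxidative demethylation of 1,4-dimethoxyarenes: two one-electron oxidations per ring, water adding at the methoxy-bearing carbons and methanol leaving; the medium is acidic and cold, so the enolisable stereocentres and the trisubstituted alkenes should survive.

## Compound list

1 | chromium hexacarbonyl | O=C=[Cr](=C=O)(=C=O)(=C=O)(=C=O)=C=O | starting material
2 | lithium acetylpentacarbonylchromate | [Li+].CC([O-])=[Cr](=C=O)(=C=O)(=C=O)(=C=O)=C=O | intermediate (not isolated)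
3 | pentacarbonyl(1-methoxyethylidene)chromium | COC(C)=[Cr](=C=O)(=C=O)(=C=O)(=C=O)=C=O | intermediate
4 | fumaraldehyde bis(dimethyl acetal), (E)-1,1,4,4-tetramethoxybut-2-ene | COC(OC)/C=C/C(OC)OC | starting material
5 | fumaraldehyde, (E)-but-2-enedial | O=C/C=C/C=O | intermediate
6 | μ-[(2E,4E,6E)-1,8-dimethoxyocta-2,4,6-triene-1,8-diylidene]bis(pentacarbonylchromium) | COC(/C=C/C=C/C=C/C(OC)=[Cr](=C=O)(=C=O)(=C=O)(=C=O)=C=O)=[Cr](=C=O)(=C=O)(=C=O)(=C=O)=C=O | intermediate
7 | geranyl bromide | BrC/C=C(\C)CCC=C(C)C | starting material
8 | ethynylmagnesium bromide | C#C[Mg]Br | starting material
9 | (E)-5,9-dimethyldeca-4,8-dien-1-yne | C#CC/C=C(\C)CCC=C(C)C | intermediate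
10 | bis(η6-arene)tricarbonylchromium complex of 11 (one Cr(CO)3 on each phenol ring; written as ligand plus two Cr(CO)3 fragments) | Oc1c(/C=C/c2cc(OC)cc(C/C=C(\C)CCC=C(C)C)c2O)cc(OC)cc1C/C=C(\C)CCC=C(C)C.O=C=[Cr](=C=O)=C=O.O=C=[Cr](=C=O)=C=O | intermediate (not isolated)
11 | 2,2'-[(E)-ethene-1,2-diyl]bis(6-geranyl-4-methoxyphenol) | Oc1c(/C=C/c2cc(OC)cc(C/C=C(\C)CCC=C(C)C)c2O)cc(OC)cc1C/C=C(\C)CCC=C(C)C | intermediate
12 | (E)-1,2-bis(3-geranyl-2,5-dimethoxyphenyl)ethene | COc1cc(C/C=C(\C)CCC=C(C)C)c(OC)c(/C=C/c2cc(OC)cc(C/C=C(\C)CCC=C(C)C)c2OC)c1 | intermediate
13 | magnesium 2,3-bis(3-geranyl-2,5-dimethoxyphenyl)succinate (C-2 and C-3 undefined, diastereomer mixture) | [Mg+2].[O-]C(=O)C(c1cc(OC)cc(C/C=C(\C)CCC=C(C)C)c1OC)C(C([O-])=O)c1cc(OC)cc(C/C=C(\C)CCC=C(C)C)c1OC | intermediate (not isolated)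
14 | dimethyl 2,3-bis(3-geranyl-2,5-dimethoxyphenyl)succinate (meso/racemic mixture, C-2 and C-3 undefined) | COC(=O)C(c1cc(OC)cc(C/C=C(\C)CCC=C(C)C)c1OC)C(C(=O)OC)c1cc(OC)cc(C/C=C(\C)CCC=C(C)C)c1OC | intermediate
15 | dimethyl (2R,3S)-2,3-bis(3-geranyl-2,5-dimethoxyphenyl)succinate (meso) | COC(=O)[C@H](c1cc(OC)cc(C/C=C(\C)CCC=C(C)C)c1OC)[C@@H](C(=O)OC)c1cc(OC)cc(C/C=C(\C)CCC=C(C)C)c1OC | intermediate
16 | dimethyl (2R,3S)-2,3-bis(5-geranyl-3,6-dioxocyclohexa-1,4-dien-1-yl)succinate (meso) | COC(=O)[C@H](C1=CC(=O)C=C(C/C=C(\C)CCC=C(C)C)C1=O)[C@@H](C(=O)OC)C1=CC(=O)C=C(C/C=C(\C)CCC=C(C)C)C1=O | target

## Step count and least certain steps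

Total step count: 9. Longest linear sequence: 7 steps (steps 1, 3, 5, 6, 7, 8, 9); steps 2 and 4 are one-step side branches.

**Step 5 (key step).** The most likely failure is incomplete twofold annulation. After one ring has formed, the remaining polyenyl carbene terminus is a strong conjugate acceptor and may be attacked by phenol oxygen of another molecule or may decompose, and the terminal alkyne may oligomerise on chromium. The triene-bridged bis(carbene) has no direct precedent for this behaviour. The fallback gives up the two-directional mode and sets out from 3 and 9. Compound 3 is condensed (Et3N, Me3SiCl) with commercial 2,2-dimethoxyacetaldehyde, extracted from its aqueous solution and dried, to pentacarbonyl[(2E)-1,4,4-trimethoxybut-2-en-1-ylidene]chromium F1. A single benzannulation of F1 with 9 (THF, 50 °C, then air), with a dilute aqueous acid work-up that unmasks the acetal, should give 3-geranyl-2-hydroxy-5-methoxybenzaldehyde F2. Methylation (MeI, K2CO3) gives 3-geranyl-2,5-dimethoxybenzaldehyde F3, and McMurry coupling (TiCl4, Zn, THF, reflux; low-valent titanium) joins two molecules of F3. The route is rejoined at 12.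

**Step 3.** The free dialdehyde may oligomerise under the amine, and deprotonated 3 may add in conjugate fashion to the mono-condensed alkenylcarbene instead of to the second aldehyde. The fallback builds the bridge one end at a time and sets out from 4 and 3. Partial hydrolysis of 4 (Amberlyst-15, acetone with limited water) gives the stable (E)-4,4-dimethoxybut-2-enal F4. Condensation of F4 with 3 gives pentacarbonyl[(2E,4E)-1,6,6-trimethoxyhexa-2,4-dien-1-ylidene]chromium F5. Mild acid hydrolysis of the acetal gives pentacarbonyl[(2E,4E)-1-methoxy-6-oxohexa-2,4-dien-1-ylidene]chromium F6, and a second condensation of F6 with 3 returns to the route at 6.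

**Step 7.** The electron-rich stilbene is reduced near the potential of CO2 itself, so direct CO2 reduction may compete. Traces of water may protonate the carbanions, leading to hydrogenation or monocarboxylation. The fallback separates reduction from carboxylation and sets out from 12. Lithium metal with catalytic naphthalene in THF at low temperature should reduce 12 fully to 1,2-dilithio-1,2-bis(3-geranyl-2,5-dimethoxyphenyl)ethane F7 before any CO2 is present. Gaseous CO2 is then admitted, and acidification with dilute HCl gives 2,3-bis(3-geranyl-2,5-dimethoxyphenyl)succinic acid F8 as a diastereomer mixture. This is esterified (MeI, K2CO3, DMF) and rejoins the route at 14.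

**Step 8.** Stereochemical convergence may be incomplete, because the energy difference between the isomers may be small and the lipophilic chains may prevent the meso diester from crystallising out of the equilibrium. The fallback replaces one-pot convergence by separation with recycling and sets out from 14. The diastereomers are separated by chromatography, the meso isomer is taken on, and the racemic dimethyl (2S,3S)/(2R,3R)-2,3-bis(3-geranyl-2,5-dimethoxyphenyl)succinate F9 is returned to the NaOMe equilibration until it is consumed. The route is rejoined at 15.

**Step 9.** The one-electron oxidant may also attack the electron-rich alkenes or the activated CH2 and CH positions, one ring may be oxidised without the other, and the product may tautomerise during a slow reaction. The fallback changes to a two-stage electrochemical route and sets out from 15. Anodic oxidation at a carbon anode in methanol buffered with LiClO4 and 2,6-lutidine at 0 °C, at a potential below that of the alkenes, should give the bis(quinone bisketal) dimethyl (2R,3S)-2,3-bis(5-geranyl-3,3,6,6-tetramethoxycyclohexa-1,4-dien-1-yl)succinate F10. Hydrolysis with dilute aqueous acid in acetone then returns to the route at 16.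

## Further compounds

F1 | step 5 | pentacarbonyl[(2E)-1,4,4-trimethoxybut-2-en-1-ylidene]chromium | COC(/C=C/C(OC)OC)=[Cr](=C=O)(=C=O)(=C=O)(=C=O)=C=O
F2 | step 5 | 3-geranyl-2-hydroxy-5-methoxybenzaldehyde | O=Cc1cc(OC)cc(C/C=C(\C)CCC=C(C)C)c1O
F3 | step 5 | 3-geranyl-2,5-dimethoxybenzaldehyde | O=Cc1cc(OC)cc(C/C=C(\C)CCC=C(C)C)c1OC
F4 | step 3 | (E)-4,4-dimethoxybut-2-enal | COC(OC)/C=C/C=O
F5 | step 3 | pentacarbonyl[(2E,4E)-1,6,6-trimethoxyhexa-2,4-dien-1-ylidene]chromium | COC(/C=C/C=C/C(OC)OC)=[Cr](=C=O)(=C=O)(=C=O)(=C=O)=C=O
F6 | step 3 | pentacarbonyl[(2E,4E)-1-methoxy-6-oxohexa-2,4-dien-1-ylidene]chromium | COC(/C=C/C=C/C=O)=[Cr](=C=O)(=C=O)(=C=O)(=C=O)=C=O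
F7 | step 7 | 1,2-dilithio-1,2-bis(3-geranyl-2,5-dimethoxyphenyl)ethane | [Li]C(c1cc(OC)cc(C/C=C(\C)CCC=C(C)C)c1OC)C([Li])c1cc(OC)cc(C/C=C(\C)CCC=C(C)C)c1OC
F8 | step 7 | 2,3-bis(3-geranyl-2,5-dimethoxyphenyl)succinic acid (diastereomer mixture) | OC(=O)C(c1cc(OC)cc(C/C=C(\C)CCC=C(C)C)c1OC)C(C(=O)O)c1cc(OC)cc(C/C=C(\C)CCC=C(C)C)c1OC
F9 | step 8 | dimethyl (2S,3S)-2,3-bis(3-geranyl-2,5-dimethoxyphenyl)succinate (racemic; one enantiomer drawn) | COC(=O)[C@H](c1cc(OC)cc(C/C=C(\C)CCC=C(C)C)c1OC)[C@H](C(=O)OC)c1cc(OC)cc(C/C=C(\C)CCC=C(C)C)c1OC
F10 | step 9 | dimethyl (2R,3S)-2,3-bis(5-geranyl-3,3,6,6-tetramethoxycyclohexa-1,4-dien-1-yl)succinate (meso) | COC(=O)[C@H](C1=CC(OC)(OC)C=C(C/C=C(\C)CCC=C(C)C)C1(OC)OC)[C@@H](C(=O)OC)C1=CC(OC)(OC)C=C(C/C=C(\C)CCC=C(C)C)C1(OC)OC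
A1 | alternative 1 | dimethyl meso-2,3-bis(3-geranyl-5-hydroxy-2-methoxyphenyl)succinate | COC(=O)[C@H](c1cc(O)cc(C/C=C(\C)CCC=C(C)C)c1OC)[C@@H](C(=O)OC)c1cc(O)cc(C/C=C(\C)CCC=C(C)C)c1OC
A2 | alternative 1 | 3-geranyl-4,4-dimethoxycyclohexa-2,5-dien-1-one | COC1(OC)C=CC(=O)C=C1C/C=C(\C)CCC=C(C)C
A3 | alternative 1 | 1,4-dimethoxy-1,4-bis(trimethylsilyloxy)buta-1,3-diene (double-bond isomer mixture) | COC(O[Si](C)(C)C)=CC=C(OC)O[Si](C)(C)C
A4 | alternative 1 | 3-geranyl-4-methoxyphenol | COc1ccc(O)cc1C/C=C(\C)CCC=C(C)C
A5 | alternative 2 | dimethyl meso-2,3-bis(3-geranyl-2,5-dimethoxyphenyl)succinate | COC(=O)[C@H](c1cc(OC)cc(C/C=C(\C)CCC=C(C)C)c1OC)[C@@H](C(=O)OC)c1cc(OC)cc(C/C=C(\C)CCC=C(C)C)c1OC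
A6 | alternative 2 | dimethyl meso-2,3-bis(3-bromo-2,5-dimethoxyphenyl)succinate | COC(=O)[C@H](c1cc(OC)cc(Br)c1OC)[C@@H](C(=O)OC)c1cc(OC)cc(Br)c1OC
A7 | alternative 2 | geranyltributylstannane | CCCC[Sn](CCCC)(CCCC)C/C=C(\C)CCC=C(C)C
A8 | alternative 3 | meso-2,3-bis(3-geranyl-2,5-dimethoxyphenyl)succinic acid | OC(=O)[C@H](c1cc(OC)cc(C/C=C(\C)CCC=C(C)C)c1OC)[C@@H](C(=O)O)c1cc(OC)cc(C/C=C(\C)CCC=C(C)C)c1OC
A9 | alternative 3 | (E)-1,2-bis(3-geranyl-2,5-dimethoxyphenyl)ethene | COc1cc(C/C=C(\C)CCC=C(C)C)c(OC)c(/C=C/c2cc(OC)cc(C/C=C(\C)CCC=C(C)C)c2OC)c1
A10 | alternative 3 | 3-geranyl-2,5-dimethoxybenzaldehyde | O=Cc1cc(OC)cc(C/C=C(\C)CCC=C(C)C)c1OC
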